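**Plan**

1. Cembrane numbering is used: C1 (i-Pr), C4 (Me), C6 (lactone O), C8 (carries lactone C19), C12 (carries ester C20), C13 (OH). The hardest task is closing the 14-membered carbocycle C1–C14 while also securing the (1E,3E)-diene and the C11=C12 enoate, in which ring atoms C10 and C13 are trans, next to C13–OH.
2. Enabling feature: C13(OH)–C14H2–C1(i-Pr)=C2H is a carbonyl-ene retron. Moving C1=C2 back gives the skipped diene C14H2=C1–C2H2–C3H=C4. Its doubly allylic C2–H is the only transferable hydrogen, because the i-Pr methine C–H lies in the alkene plane. A C–H bond is therefore the only handle needed, and the ring closure itself creates the conjugated diene.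
3. Cuts, in retrosynthetic order: C12–C20 (CO/MeOH on alkyne C11≡C12); C13–C14 (ene, opening the ring to an ynal); C8–C19 (CO on alkyne C7≡C8); C2–C3 and C4–CH3 (carboalumination/allylation); C5–C6 (propargylation); C6–C7 and C12–C13 (C1 units on hexa-1,5-diyne, which supplies C7–C12).
4. Forward order: the chain is grown on hexadiyne. The butenolide ring comes first (OH-directed distal trans-hydroalumination, iodination, carbonylative lactonisation). The carbocycle follows (ene), then the ester (OH-directed proximal trans-hydrostannation, methoxycarbonylation). Both carboxyl carbons come from CO.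
5. Stereochemistry: C6 (R) comes from a chiral-phosphoric-acid-catalysed propargylation. C13 forms uncontrolled in the ene step, and both epimers are funnelled to S by oxidation and Noyori transfer hydrogenation. C3=C4 comes from syn-carboalumination, C1=C2 from the ene transition state, and C7=C8 and C11=C12 from the two trans-hydrometalations.

Key step: step 11

Assumption: the facial sense of (R)-TRIP towards ynal 12, and of the (S,S)-Ru catalyst towards ynone 25, is taken to be that known for aryl/alkenyl aldehydes and for simple alkyl alkynyl ketones, with the alkynyl group playing the part of the unsaturated substituent.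

**Step 1**
Reactants: 1 prop-2-yn-1-ol; 2 isopropylmagnesium chloride
Product: 4 3-methyl-2-methylidenebutan-1-ol, via oxamagnesacycle 3 (not isolated)
Conditions: 2 (3 equiv), CuI (10 mol %), THF, 0 °C to rt; then aq NH4Cl
Reagents that add atoms: none
Why: Copper-catalysed, alkoxide-directed anti-carbomagnesiation of propargyl alcohol should place the isopropyl group on the internal alkyne carbon and magnesium on the terminal one in a five-membered chelate, whose protonolysis gives the 2-substituted allylic alcohol.

**Step 2**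
Reactants: 4 3-methyl-2-methylidenebutan-1-ol
Product: 5 2-(bromomethyl)-3-methylbut-1-ene
Conditions: PBr3 (0.4 equiv), Et2O, 0 °C
Reagents that add atoms: phosphorus tribromide, BrP(Br)Br
Why: Bromination of a primary allylic alcohol with PBr3 (SN2) should be clean, since the SN2′ path gives the same compound because the allyl unit is symmetrical.

**Step 3**
Reactants: 6 hexa-1,5-diyne
Product: 9 tert-butyl(hepta-2,6-diyn-1-yloxy)dimethylsilane, via lithium acetylide 7 (not isolated), via lithium alkoxide 8 (not isolated)
Conditions: 6 (2.5 equiv), n-BuLi (1 equiv), THF, −78 °C; (CH2O)n, to rt; TBSCl, DMAP (cat.), rt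
Reagents that add atoms: paraformaldehyde (as formaldehyde), C=O; tert-butyldimethylsilyl chloride, CC(C)(C)[Si](C)(C)Cl
Why: Monolithiation of the diyne used in excess, hydroxymethylation of the acetylide and silylation of the lithium alkoxide in the same flask should give the C7–C13 unit with C13 masked as a silyl ether that survives steps 4–8.

**Step 4**
Reactants: 9 tert-butyl(hepta-2,6-diyn-1-yloxy)dimethylsilane
Product: 12 8-[(tert-butyldimethylsilyl)oxy]octa-2,6-diynal, via silyloxy lithium acetylide 10 (not isolated), via lithium hemiaminolate 11 (not isolated)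
Conditions: n-BuLi, THF, −78 °C; DMF; inverse quench into aq KH2PO4/MTBE
Reagents that add atoms: N,N-dimethylformamide, CN(C)C=O
Why: Formylation of a lithium acetylide with DMF should install C6, since the tetrahedral adduct persists until the buffered inverse quench and so keeps the liberated amine from adding to the ynal.

**Step 5**
Reactants: 12 8-[(tert-butyldimethylsilyl)oxy]octa-2,6-diynal; 13 allenylboronic acid pinacol ester
Product: 15 (4R)-11-[(tert-butyldimethylsilyl)oxy]undeca-1,5,9-triyn-4-ol, via pinacol borate ester 14 (not isolated)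
Conditions: 13 (1.5 equiv), (R)-TRIP (5 mol %), 4 Å MS, toluene, −20 °C; aq work-up
Reagents that add atoms: none
Why: Chiral-phosphoric-acid-catalysed propargylation of an aldehyde with an allenylboronate, through a closed six-membered SE2′ transition state in which the catalyst holds a boronate oxygen and the formyl hydrogen and shields one aldehyde face, should form C5–C6 and set C6 as R.

**Step 6**
Reactants: 15 (4R)-11-[(tert-butyldimethylsilyl)oxy]undeca-1,5,9-triyn-4-ol; 5 2-(bromomethyl)-3-methylbut-1-ene
Product: 17 (4E,7R)-14-[(tert-butyldimethylsilyl)oxy]-5-methyl-2-(propan-2-yl)tetradeca-1,4-diene-8,12-diyn-7-ol, via alkenylalane 16 (not isolated)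
Conditions: AlMe3 (3 equiv), Cp2ZrCl2 (25 mol %), CH2Cl2, 0 °C to rt; volatiles off; 5, Pd(PPh3)4 (5 mol %), THF, rt
Reagents that add atoms: trimethylaluminium, C[Al](C)C
Why: Negishi zirconium-catalysed syn-methylalumination, which is selective for the terminal alkyne, should put CH3 on C4 and Al on C3 (E), and the Pd-catalysed alkenyl–allyl coupling with retention through the symmetrical π-allyl of 5 should then form C2–C3 and give the skipped diene.

**Step 7**
Reactants: 17 (4E,7R)-14-[(tert-butyldimethylsilyl)oxy]-5-methyl-2-(propan-2-yl)tetradeca-1,4-diene-8,12-diyn-7-ol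
Product: 19 (4E,7R,8Z)-14-[(tert-butyldimethylsilyl)oxy]-9-iodo-5-methyl-2-(propan-2-yl)tetradeca-1,4,8-trien-12-yn-7-ol, via cyclic alkenylaluminate 18 (not isolated)
Conditions: Red-Al, THF, 0 °C to rt; I2, −78 °C
Reagents that add atoms: iodine, II
Why: Alkoxide-directed trans-hydroalumination of the propargylic alcohol should deliver H to C7 and Al to C8 in a five-membered aluminate, and iodinolysis with retention gives the Z-iodide, while the C11≡C12 alkyne lacks a free hydroxyl and stays untouched.

**Step 8**
Reactants: 19 (4E,7R,8Z)-14-[(tert-butyldimethylsilyl)oxy]-9-iodo-5-methyl-2-(propan-2-yl)tetradeca-1,4,8-trien-12-yn-7-ol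
Product: 20 (5R)-3-{5-[(tert-butyldimethylsilyl)oxy]pent-3-yn-1-yl}-5-[(2E)-2-methyl-5-(propan-2-yl)hexa-2,5-dien-1-yl]furan-2(5H)-one
Conditions: PdCl2(PPh3)2 (5 mol %), CO (1 atm), i-Pr2NEt, THF, 45 °C
Reagents that add atoms: carbon monoxide, [C-]#[O+]
Why: Palladium-catalysed carbonylative lactonisation (oxidative addition, CO insertion, capture of the acyl-palladium by the cis C6–OH) should close the butenolide with C19 from CO and leave the C6–O bond, and hence the R configuration, untouched.

**Step 9**
Reactants: 20 (5R)-3-{5-[(tert-butyldimethylsilyl)oxy]pent-3-yn-1-yl}-5-[(2E)-2-methyl-5-(propan-2-yl)hexa-2,5-dien-1-yl]furan-2(5H)-one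
Product: 21 (5R)-3-(5-hydroxypent-3-yn-1-yl)-5-[(2E)-2-methyl-5-(propan-2-yl)hexa-2,5-dien-1-yl]furan-2(5H)-one
Conditions: HF·pyridine, THF, 0 °C
Reagents that add atoms: none
Why: Fluoride-mediated desilylation under slightly acidic conditions should free the C13 alcohol without the basic medium that could epimerise C6 of the butenolide.

**Step 10**
Reactants: 21 (5R)-3-(5-hydroxypent-3-yn-1-yl)-5-[(2E)-2-methyl-5-(propan-2-yl)hexa-2,5-dien-1-yl]furan-2(5H)-one
Product: 22 5-{(5R)-5-[(2E)-2-methyl-5-(propan-2-yl)hexa-2,5-dien-1-yl]-2-oxo-2,5-dihydrofuran-3-yl}pent-2-ynal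
Conditions: MnO2, CH2Cl2, rt
Reagents that add atoms: none
Why: Manganese dioxide oxidation is selective for the activated primary propargylic alcohol and should give the ynal under neutral conditions.

**Step 11**
Reactants: 22 5-{(5R)-5-[(2E)-2-methyl-5-(propan-2-yl)hexa-2,5-dien-1-yl]-2-oxo-2,5-dihydrofuran-3-yl}pent-2-ynal
Product: 24 (1E,3E,6R,13RS)-13-hydroxy-20-norcembra-1,3,7-trien-11-yn-19,6-olide, via chloromethylaluminium alkoxide 23 (not isolated)
Conditions: Me2AlCl (3 equiv), CH2Cl2, slow addition of 22 (final 1 mM), −78 to −40 °C; then H2O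
Reagents that add atoms: none
Why: Me2AlCl (in excess because the lactone also binds it) activates the ynal oxygen, the terminal carbon C14 of the 1,1-disubstituted alkene attacks C13 while the doubly allylic C2–H passes to oxygen through a six-centre, asynchronous carbonyl-ene transition state, and the alcohol–aluminium complex then loses methane to give alkoxide 23, which shields the product from acid. The closest known reaction type is the alkylaluminium-halide-promoted ene cyclisation of ω-alkenyl ynals to 12- to 16-membered cyclic propargylic alcohols, joined to the well-known intermolecular ene reactivity of 1,1-disubstituted alkenes towards aldehyde–Me2AlCl complexes. The one ring closed is the 14-membered carbocycle, by C13–C14 bond formation at high dilution, in the topology in which all three ene carbons (C14, C1, C2) end up inside the ring. C13 is the only new stereocentre and nothing in the substrate controls it, so both epimers are expected and both are carried on, because steps 12 and 13 erase and reset this centre. The step needs regioselective hydrogen transfer (the isopropyl methine C–H lies in the alkene plane and cannot overlap, whereas C2–H is weakened by both alkenes), site selectivity (attack by C3=C4 would give an 11-membered ring, and 1,2-addition is the rule for β-alkyl ynals) and C1=C2 geometry (C3 turns away from the isopropyl group and towards C14, which is also the arrangement in which the ten-atom tether can span C2 and C13).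

**Step 12**
Reactants: 24 (1E,3E,6R,13RS)-13-hydroxy-20-norcembra-1,3,7-trien-11-yn-19,6-olide
Product: 25 (1E,3E,6R)-13-oxo-20-norcembra-1,3,7-trien-11-yn-19,6-olide
Conditions: Dess–Martin periodinane, CH2Cl2, 0 °C
Reagents that add atoms: none
Why: Dess–Martin oxidation under mild, non-basic conditions should merge both C13 epimers into one ynone without moving the β,γ-double bond.

**Step 13**
Reactants: 25 (1E,3E,6R)-13-oxo-20-norcembra-1,3,7-trien-11-yn-19,6-olide
Product: 26 (1E,3E,6R,13S)-13-hydroxy-20-norcembra-1,3,7-trien-11-yn-19,6-olide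
Conditions: Ru(p-cymene)[(S,S)-TsDPEN] (5 mol %), i-PrOH, rt
Reagents that add atoms: none
Why: Noyori asymmetric transfer hydrogenation of an alkynyl ketone tells the alkynyl flank from the alkyl flank by catalyst control, so the (S,S)-catalyst should set C13 as S independently of the remote C6 and leave the alkyne, diene and lactone untouched.

**Step 14**
Reactants: 26 (1E,3E,6R,13S)-13-hydroxy-20-norcembra-1,3,7-trien-11-yn-19,6-olide
Product: 27 (1E,3E,6R,11Z,13S)-13-hydroxy-12-(tributylstannyl)-20-norcembra-1,3,7,11-tetraen-19,6-olide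
Conditions: [Cp*RuCl]4 (2.5 mol %), Bu3SnH (slow addition), CH2Cl2, rt
Reagents that add atoms: tributyltin hydride, CCCC[SnH](CCCC)CCCC
Why: Ruthenium-catalysed hydroxyl-directed trans-hydrostannation, in which the OH···Cl–Ru hydrogen bond steers tin to the proximal carbon C12 and H and Sn add trans, should give the alkene with C10 and C13 trans, while the crowded diene cannot reach the s-cis form needed to bind the catalyst.

**Step 15**
Reactants: 27 (1E,3E,6R,11Z,13S)-13-hydroxy-12-(tributylstannyl)-20-norcembra-1,3,7,11-tetraen-19,6-olide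
Product: 28 methyl (1E,3E,6R,11Z,13S)-13-hydroxy-19-oxo-6,19-epoxycembra-1,3,7,11-tetraen-20-oate (target CNP0173999.1)
Conditions: Pd(OAc)2 (10 mol %), Ph3As, 1,4-benzoquinone, TFA (cat.), CO (1 atm), MeOH, rt
Reagents that add atoms: carbon monoxide, [C-]#[O+]; methanol, CO
Why: Hydroxyl-assisted oxidative methoxycarbonylation of an alkenylstannane (Sn-to-Pd(II) transmetalation with retention, CO insertion, methanolysis, reoxidation of Pd(0) by benzoquinone) should replace tin by CO2Me with the geometry kept, so that the ester stands cis to C10 as in the target.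

**Compound list**

1 | prop-2-yn-1-ol | OCC#C | starting material
2 | isopropylmagnesium chloride | CC(C)[Mg]Cl | starting material
3 | 4-isopropyl-2,5-dihydro-1,2-oxamagnesole | CC(C)C1=C[Mg]OC1 | intermediate
4 | 3-methyl-2-methylidenebutan-1-ol | C=C(CO)C(C)C | intermediate
5 | 2-(bromomethyl)-3-methylbut-1-ene | C=C(CBr)C(C)C | intermediate
6 | hexa-1,5-diyne | C#CCCC#C | starting material
7 | hexa-1,5-diyn-1-yllithium | [Li]C#CCCC#C | intermediate
8 | lithium hepta-2,6-diyn-1-olate | [Li]OCC#CCCC#C | intermediate
9 | tert-butyl(hepta-2,6-diyn-1-yloxy)dimethylsilane | C#CCCC#CCO[Si](C)(C)C(C)(C)C | intermediate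
10 | {7-[(tert-butyldimethylsilyl)oxy]hepta-1,5-diyn-1-yl}lithium | [Li]C#CCCC#CCO[Si](C)(C)C(C)(C)C | intermediate
11 | lithium 8-[(tert-butyldimethylsilyl)oxy]-1-(dimethylamino)octa-2,6-diyn-1-olate | [Li]OC(N(C)C)C#CCCC#CCO[Si](C)(C)C(C)(C)C | intermediate
12 | 8-[(tert-butyldimethylsilyl)oxy]octa-2,6-diynal | O=CC#CCCC#CCO[Si](C)(C)C(C)(C)C | intermediate
13 | allenylboronic acid pinacol ester | C=C=CB1OC(C)(C)C(C)(C)O1 | starting material
14 | pinacol borate ester of 15 (O–Bpin at C6, 6R) | C#CC[C@@H](OB1OC(C)(C)C(C)(C)O1)C#CCCC#CCO[Si](C)(C)C(C)(C)C | intermediate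
15 | (4R)-11-[(tert-butyldimethylsilyl)oxy]undeca-1,5,9-triyn-4-ol | C#CC[C@@H](O)C#CCCC#CCO[Si](C)(C)C(C)(C)C | intermediate
16 | (E)-alkenyl(dimethyl)alane at C3 with C6–O–AlMe2 | C[Al](C)/C=C(C)/C[C@@H](O[Al](C)C)C#CCCC#CCO[Si](C)(C)C(C)(C)C | intermediate
17 | (4E,7R)-14-[(tert-butyldimethylsilyl)oxy]-5-methyl-2-(propan-2-yl)tetradeca-1,4-diene-8,12-diyn-7-ol | C=C(C(C)C)C/C=C(C)/C[C@@H](O)C#CCCC#CCO[Si](C)(C)C(C)(C)C | intermediate
18 | sodium 1,2-oxaaluminol-3-ene ate complex (ring O6–C6–C7=C8–Al, two 2-methoxyethoxy ligands) | [Na+].C=C(C(C)C)C/C=C(C)/C[C@H]1O[Al-](OCCOC)(OCCOC)C(CCC#CCO[Si](C)(C)C(C)(C)C)=C1 | intermediate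
19 | (4E,7R,8Z)-14-[(tert-butyldimethylsilyl)oxy]-9-iodo-5-methyl-2-(propan-2-yl)tetradeca-1,4,8-trien-12-yn-7-ol | C=C(C(C)C)C/C=C(C)/C[C@@H](O)/C=C(\I)CCC#CCO[Si](C)(C)C(C)(C)C | intermediate
20 | (5R)-3-{5-[(tert-butyldimethylsilyl)oxy]pent-3-yn-1-yl}-5-[(2E)-2-methyl-5-(propan-2-yl)hexa-2,5-dien-1-yl]furan-2(5H)-one | C=C(C(C)C)C/C=C(C)/C[C@H]1OC(=O)C(CCC#CCO[Si](C)(C)C(C)(C)C)=C1 | intermediate
21 | (5R)-3-(5-hydroxypent-3-yn-1-yl)-5-[(2E)-2-methyl-5-(propan-2-yl)hexa-2,5-dien-1-yl]furan-2(5H)-one | C=C(C(C)C)C/C=C(C)/C[C@H]1OC(=O)C(CCC#CCO)=C1 | intermediate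
22 | 5-{(5R)-5-[(2E)-2-methyl-5-(propan-2-yl)hexa-2,5-dien-1-yl]-2-oxo-2,5-dihydrofuran-3-yl}pent-2-ynal | C=C(C(C)C)C/C=C(C)/C[C@H]1OC(=O)C(CCC#CC=O)=C1 | intermediate
23 | chloro(methyl)aluminium alkoxide of 24 | C[Al](Cl)OC1C#CCCC2=C[C@@H](C/C(C)=C/C=C(/C(C)C)C1)OC2=O | intermediate
24 | (1E,3E,6R,13RS)-13-hydroxy-20-norcembra-1,3,7-trien-11-yn-19,6-olide (both C13 epimers) | OC1C#CCCC2=C[C@@H](C/C(C)=C/C=C(/C(C)C)C1)OC2=O | intermediate
25 | (1E,3E,6R)-13-oxo-20-norcembra-1,3,7-trien-11-yn-19,6-olide | O=C1C#CCCC2=C[C@@H](C/C(C)=C/C=C(/C(C)C)C1)OC2=O | intermediate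
26 | (1E,3E,6R,13S)-13-hydroxy-20-norcembra-1,3,7-trien-11-yn-19,6-olide | O[C@@H]1C#CCCC2=C[C@@H](C/C(C)=C/C=C(/C(C)C)C1)OC2=O | intermediate
27 | (1E,3E,6R,11Z,13S)-13-hydroxy-12-(tributylstannyl)-20-norcembra-1,3,7,11-tetraen-19,6-olide | CCCC[Sn](CCCC)(CCCC)/C1=C\CCC2=C[C@@H](C/C(C)=C/C=C(/C(C)C)C[C@@H]1O)OC2=O | intermediate
28 | methyl (1E,3E,6R,11Z,13S)-13-hydroxy-19-oxo-6,19-epoxycembra-1,3,7,11-tetraen-20-oate (CNP0173999.1) | COC(=O)/C1=C\CCC2=C[C@@H](C/C(C)=C/C=C(/C(C)C)C[C@@H]1O)OC2=O | target

**Step count**

Total step count: 15. Longest linear sequence: 13 (steps 3–15).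

**Steps most likely to fail**

Step 11 (ene macrocyclisation).
- Risk: Intermolecular ene reaction (oligomerisation) may outrun ring closure, because the linear C10–C13 ynal unit holds the reacting ends apart. Hydrogen transfer may also give part of the wrong C1=C2 geometry.
- Fallback (a temporary ring on the alkyne): It sets out from 22, which with Co2(CO)8 in CH2Cl2 should give the hexacarbonyldicobalt complex of the ynal F1. The C2Co2 tetrahedrane bends C10–C11–C12–C13 to about 140°, shields the triple bond against conjugate attack and stabilises positive charge at C13 (Nicholas-type activation). Closure with BF3·OEt2 at the same dilution should then give the hexacarbonyldicobalt complex of the macrocyclic alcohol F2. Oxidative decomplexation with ceric ammonium nitrate in acetone at low temperature returns to the route at 24.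

Step 12 (oxidation, and the life of ketone 25 up to step 13).
- Risk: The C14 methylene lies between the ynone carbonyl and the diene. Its enolisation may move C1=C2 into conjugation or start decomposition.
- Fallback (no ketone): It sets out from 24, whose C13 epimers are separated by chromatography. The 13S epimer is 26 itself. The 13R epimer F3 is inverted by a Mitsunobu reaction with chloroacetic acid (PPh3, DIAD, THF, 0 °C) to the 13S chloroacetate F4. Thiourea/NaHCO3 in EtOH should cleave this ester without touching the lactone, and the fallback returns to the route at 26.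

Step 15 (oxidative methoxycarbonylation).
- Risk: Pd(II)/benzoquinone may attack the 1,3-diene (oxidative 1,4-functionalisation), or protodestannylation by the acid additive may outrun transmetalation.
- Fallback (redox-neutral Pd(0) carbonylation): It sets out from 27. Iododestannylation (I2, CH2Cl2, −78 °C) should give, with retention, the (11Z)-12-iodo allylic alcohol F5. Pd(PPh3)4, CO (1 atm), MeOH and Et3N in DMF at 40 °C should convert F5 into the methyl ester, which returns to the route at 28.

**Further compounds**

F1 | step 11 | hexacarbonyldicobalt complex of ynal 22 (C11≡C12 bound as C2Co2 tetrahedrane) | C=C(C(C)C)C/C=C(C)/C[C@H]1OC(=O)C(CCC23C4(C=O)[Co]2(=C=O)(=C=O)(=C=O)[Co]34(=C=O)(=C=O)=C=O)=C1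
F2 | step 11 | hexacarbonyldicobalt complex of macrocyclic alcohol 24 | OC1C34C5(CCC2=C[C@@H](C/C(C)=C/C=C(/C(C)C)C1)OC2=O)[Co]3(=C=O)(=C=O)(=C=O)[Co]45(=C=O)(=C=O)=C=O
F3 | step 12 | (1E,3E,6R,13R)-13-hydroxy-20-norcembra-1,3,7-trien-11-yn-19,6-olide | O[C@H]1C#CCCC2=C[C@@H](C/C(C)=C/C=C(/C(C)C)C1)OC2=O
F4 | step 12 | (1E,3E,6R,13S)-13-(chloroacetoxy)-20-norcembra-1,3,7-trien-11-yn-19,6-olide | O=C(CCl)O[C@@H]1C#CCCC2=C[C@@H](C/C(C)=C/C=C(/C(C)C)C1)OC2=O
F5 | step 15 | (1E,3E,6R,11Z,13S)-13-hydroxy-12-iodo-20-norcembra-1,3,7,11-tetraen-19,6-olide | I/C1=C\CCC2=C[C@@H](C/C(C)=C/C=C(/C(C)C)C[C@@H]1O)OC2=O
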